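**Plan**

- Retrosynthesis: the acyl–O bond at the lactol of ring D (five-membered lactol lactone) is cut first. Ring C (dioxepinone) is then cut at both bonds of its ester carbonyl, the ring A aryl–C(=O) bond and the C(=O)–O bond to ring B, with CO as the one-carbon unit. The diaryl ether C–O bond, the ring A C–I bond and the formyl C–C bonds of both rings follow.
- Enabling feature: the ring C carbonyl carbon sits on a ring A carbon that is para to the methoxy group, so it can be iodinated. Across the ether oxygen it lies next to a ring B phenolic oxygen, so palladium can join iodide, CO and that phenol although the carbonyl is flanked by methyl and aryloxy groups.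
- Forward: ring A phenol 8 (4 steps from 3,5-dimethoxytoluene) and ring B fluoro aldehyde 15 (4 steps from 2,4-dihydroxy-3-methylbenzoic acid) are joined by SNAr, deallylated and iodinated. Ring C then closes by carbonylative lactonisation, and ring D closes when the benzyl ester next to the aldehyde is hydrogenolysed.
- Stereochemistry: the single stereocentre (lactol carbon, R) is set by acylative dynamic kinetic resolution of the racemising lactol and unveiled last by lipase-mediated acyl transfer, which leaves the C–O bond at the stereocentre intact.

Key step: step 12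

Assumption: a 3-hydroxyphthalide lactol epimerises through its open formyl acid; it is assumed that the free (R)-lactol, released last under neutral anhydrous conditions and handled cold without base, keeps its configuration, and that the hand of the isothiourea giving the (R)-acylal is found in a test run (both hands are available).

**Route**

Step 1
Reactants: 1 3,5-dimethoxytoluene
Product: 4 2,6-dimethoxy-4-methylbenzaldehyde, via aryllithium 2 (not isolated), via lithium aminoalkoxide 3 (not isolated)
Conditions: n-BuLi, TMEDA, THF, 0 °C to rt; DMF, 0 °C; aq. HCl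
Reagents that add atoms: N,N-dimethylformamide, CN(C)C=O
Why: Directed ortho-lithiation occurs at the ring C–H between the two methoxy groups and the aryllithium is formylated by DMF (Bouveault aldehyde synthesis), giving a symmetrical aldehyde in which both methoxy groups are equivalent.

Step 2
Reactants: 4 2,6-dimethoxy-4-methylbenzaldehyde
Product: 6 2-hydroxy-6-methoxy-4-methylbenzaldehyde, via aryloxydichloroborane 5 (not isolated)
Conditions: BCl3 (1.1 equiv), CH2Cl2, −78 to 0 °C; H2O
Reagents that add atoms: none
Why: Chelation-controlled demethylation: BCl3 bound to the aldehyde oxygen cleaves one of the two equivalent ortho methoxy groups, and the chelated aryloxyborane formed should resist a second cleavage at low temperature.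

Step 3
Reactants: 6 2-hydroxy-6-methoxy-4-methylbenzaldehyde
Product: 7 2-(hydroxymethyl)-3-methoxy-5-methylphenol
Conditions: NaBH4, MeOH, 0 °C; aq. NH4Cl
Reagents that add atoms: none
Why: Hydride reduction of the aryl aldehyde to the benzylic alcohol with nothing else reducible present, with a mild quench so that the electron-rich salicyl alcohol does not form a quinone methide.

Step 4
Reactants: 7 2-(hydroxymethyl)-3-methoxy-5-methylphenol
Product: 8 3-methoxy-5-methyl-2-{[(triisopropylsilyl)oxy]methyl}phenol
Conditions: i-Pr3SiCl (1.05 equiv), imidazole, DMF, 0 °C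
Reagents that add atoms: chlorotriisopropylsilane, CC(C)[Si](Cl)(C(C)C)C(C)C
Why: Selective O-silylation: the primary alcohol reacts faster with the bulky chlorosilane than the hindered, hydrogen-bonded phenol, and the triisopropylsilyl ether is chosen to survive fluoride, base and mild acid in steps 9 to 14.

Step 5
Reactants: 9 2,4-dihydroxy-3-methylbenzoic acid
Product: 10 benzyl 2,4-dihydroxy-3-methylbenzoate
Conditions: BnBr, KHCO3, DMF, 40 °C
Reagents that add atoms: benzyl bromide, BrCc1ccccc1
Why: Hydrogencarbonate deprotonates only the carboxylic acid, so SN2 alkylation with benzyl bromide should give the ester with both phenols free; the benzyl ester can later be removed without acid or base.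

Step 6
Reactants: 10 benzyl 2,4-dihydroxy-3-methylbenzoate
Product: 11 benzyl 5-fluoro-2,4-dihydroxy-3-methylbenzoate
Conditions: Selectfluor (1.05 equiv), MeCN, 0 °C to rt
Reagents that add atoms: Selectfluor, F[N+]12CC[N+](CCl)(CC1)CC2.F[B-](F)(F)F.F[B-](F)(F)F
Why: Electrophilic aromatic fluorination at C5, the only unsubstituted position ortho to one hydroxyl and para to the other (C6 is meta to both).

Step 7
Reactants: 11 benzyl 5-fluoro-2,4-dihydroxy-3-methylbenzoate
Product: 12 benzyl 2,4-bis(allyloxy)-5-fluoro-3-methylbenzoate
Conditions: allyl bromide (3 equiv), K2CO3, DMF, 55 °C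
Reagents that add atoms: allyl bromide, C=CCBr
Why: Williamson etherification of both phenoxides, with warming for the hydroxyl that is hydrogen-bonded to the ester; allyl ethers tolerate the amide base and the SNAr step and come off under neutral conditions.

Step 8
Reactants: 12 benzyl 2,4-bis(allyloxy)-5-fluoro-3-methylbenzoate
Product: 15 benzyl 4,6-bis(allyloxy)-3-fluoro-2-formyl-5-methylbenzoate, via arylmagnesium chloride 13 (not isolated), via magnesium aminoalkoxide 14 (not isolated)
Conditions: TMPMgCl·LiCl (1.3 equiv), THF, −20 to 0 °C; DMF, −20 °C; aq. HCl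
Reagents that add atoms: N,N-dimethylformamide, CN(C)C=O
Why: Directed ortho-magnesiation at the only ring C–H, which lies between fluorine and the ester and is acidified by both; the arylmagnesium tolerates the ester at low temperature and is formylated by DMF (Bouveault aldehyde synthesis).

Step 9
Reactants: 8 3-methoxy-5-methyl-2-{[(triisopropylsilyl)oxy]methyl}phenol; 15 benzyl 4,6-bis(allyloxy)-3-fluoro-2-formyl-5-methylbenzoate
Product: 16 benzyl 4,6-bis(allyloxy)-2-formyl-3-[3-methoxy-5-methyl-2-(triisopropylsilyloxymethyl)phenoxy]-5-methylbenzoate
Conditions: dry K2CO3, DMF, 90 °C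
Reagents that add atoms: none
Why: Nucleophilic aromatic substitution (addition–elimination): the potassium phenoxide of 8 attacks the fluorine-bearing carbon, activated by the ortho formyl group and the meta ester, while the two allyloxy groups are twisted out of conjugation by their neighbours and donate little.

Step 10
Reactants: 16 bis(allyl) diaryl ether
Product: 17 benzyl 2-formyl-4,6-dihydroxy-3-[3-methoxy-5-methyl-2-(triisopropylsilyloxymethyl)phenoxy]-5-methylbenzoate
Conditions: Pd(PPh3)4 (5 mol%), PhNHMe (4 equiv), THF, rt
Reagents that add atoms: none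
Why: Tsuji–Trost-type deallylation: zerovalent palladium ionises both aryl allyl ethers, whose phenoxides are stabilised by the ortho or para ester, and N-methylaniline traps the allyl complex without condensing irreversibly with the aldehyde.

Step 11
Reactants: 17 diaryl ether diphenol
Product: 18 benzyl 2-formyl-4,6-dihydroxy-3-[2-iodo-5-methoxy-3-methyl-6-(triisopropylsilyloxymethyl)phenoxy]-5-methylbenzoate
Conditions: N-iodosuccinimide (1.05 equiv), CF3CO2H (10 mol%), MeCN, 0 °C
Reagents that add atoms: N-iodosuccinimide, O=C1CCC(=O)N1I
Why: Electrophilic aromatic iodination: ring B has no free position, and on ring A the carbon para to the methoxy group and ortho to the ether oxygen should be the more activated of the two free positions, since methoxy is a stronger para director than the electron-poor aryloxy group.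

Step 12
Reactants: 18 iodo diaryl ether diphenol
Product: 19 depsidone formyl benzyl ester (ring C closed)
Conditions: Pd(OAc)2 (10 mol%), Xantphos (12 mol%), CO (1 atm), Et3N (3 equiv), toluene (0.01 M), 90 °C
Reagents that add atoms: carbon monoxide, [C-]#[O+]
Why: Zerovalent palladium generated from Pd(OAc)2 and Xantphos adds oxidatively to the ring A C–I bond, CO inserts to give an aroyl complex of divalent palladium, and the ring B phenoxide ortho to the ether oxygen displaces the metal, so the aryl–carbonyl C–C bond and the ester C–O bond form in one operation. The closest known reaction type is the palladium-catalysed intramolecular aryloxycarbonylation (carbonylative lactonisation) of halo-phenols. Ring C closes by 7-exo-trig acyl substitution, equivalent to C–O reductive elimination from an eight-membered aroyl(aryloxo)palladium chelate held together by the diaryl ether. No stereocentre is formed. The step needs selectivity between the two phenols and between ring closure and intermolecular esterification: only the hydroxyl ortho to the ether can reach the aroyl palladium, the other being para to the ether and hydrogen-bonded to its benzyl ester, and high dilution favours the intramolecular path while CO insertion should outrun direct aryl–oxygen coupling. The aroyl palladium is electrophilic enough to acylate although its carbon is flanked by methyl and aryloxy groups, which a preformed benzoate would resist.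

Step 13
Reactants: 19 depsidone formyl benzyl ester
Product: 21 racemic ring D lactol (3-hydroxyphthalide) of the silyl-protected depsidone, via formyl acid 20 (not isolated)
Conditions: H2 (1 atm), 10% Pd/C, EtOAc, rt
Reagents that add atoms: none
Why: Hydrogenolysis of the benzyl ester gives the 2-formylbenzoic acid, which should close at once to the lactol (ring–chain tautomerism), shielding the aldehyde from reduction and leaving the base-sensitive ring C lactone untouched; the lactol forms as a racemate.

Step 14
Reactants: 21 racemic lactol
Product: 22 (R)-lactol isobutyrate (acylal) of the silyl-protected depsidone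
Conditions: (i-PrCO)2O (1.5 equiv), benzotetramisole (10 mol%, hand chosen for R), i-Pr2NEt, CHCl3, 0 °C
Reagents that add atoms: isobutyric anhydride, CC(C)C(=O)OC(=O)C(C)C
Why: Acylative dynamic kinetic resolution of a 3-hydroxyphthalide: the lactol epimerises through its open formyl carboxylate under amine base while the chiral acyl-isothiouronium ion acylates one enantiomer much faster, so the material should converge on the (R)-acylal under catalyst control, the chelated and doubly flanked phenol staying free.

Step 15
Reactants: 22 (R)-lactol isobutyrate, silyl-protected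
Product: 23 (R)-lactol isobutyrate with free hydroxymethyl group
Conditions: HF·pyridine, pyridine, THF, 0 °C to rt
Reagents that add atoms: none
Why: Fluoride-mediated cleavage of the silyl ether under buffered conditions that should neither open the ring C lactone nor ionise the acylal, so the stereocentre is not touched.

Step 16
Reactants: 23 (R)-lactol isobutyrate with free hydroxymethyl group
Product: 24 target CNP0367167.1 as the (R)-lactol
Conditions: Candida rugosa lipase, n-BuOH (5 equiv), MTBE, 20 °C; filter, concentrate cold
Reagents that add atoms: none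
Why: Lipase-catalysed transesterification moves the isobutyryl group to butanol by acyl–oxygen cleavage, so the lactol C–O bond and its (R) configuration are retained, and the absence of water and base suppresses ring opening of the lactol.

**Compound list**

1 | 3,5-dimethoxytoluene | COc1cc(C)cc(OC)c1 | starting material
2 | 2,6-dimethoxy-4-methylphenyllithium (not isolated) | [Li]c1c(OC)cc(C)cc1OC | intermediate
3 | lithium (dimethylamino)(2,6-dimethoxy-4-methylphenyl)methanolate (not isolated) | CN(C)C(O[Li])c1c(OC)cc(C)cc1OC | intermediate
4 | 2,6-dimethoxy-4-methylbenzaldehyde | COc1cc(C)cc(OC)c1C=O | intermediate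
5 | dichloro(2-formyl-3-methoxy-5-methylphenoxy)borane (not isolated) | COc1cc(C)cc(OB(Cl)Cl)c1C=O | intermediate
6 | 2-hydroxy-6-methoxy-4-methylbenzaldehyde | COc1cc(C)cc(O)c1C=O | intermediate
7 | 2-(hydroxymethyl)-3-methoxy-5-methylphenol | COc1cc(C)cc(O)c1CO | intermediate
8 | 3-methoxy-5-methyl-2-{[(triisopropylsilyl)oxy]methyl}phenol | COc1cc(C)cc(O)c1CO[Si](C(C)C)(C(C)C)C(C)C | intermediate
9 | 2,4-dihydroxy-3-methylbenzoic acid | Cc1c(O)ccc(C(=O)O)c1O | starting material
10 | benzyl 2,4-dihydroxy-3-methylbenzoate | Cc1c(O)ccc(C(=O)OCc2ccccc2)c1O | intermediate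
11 | benzyl 5-fluoro-2,4-dihydroxy-3-methylbenzoate | Cc1c(O)c(F)cc(C(=O)OCc2ccccc2)c1O | intermediate
12 | benzyl 2,4-bis(allyloxy)-5-fluoro-3-methylbenzoate | Cc1c(OCC=C)c(F)cc(C(=O)OCc2ccccc2)c1OCC=C | intermediate
13 | arylmagnesium chloride from 12, magnesium between fluorine and ester (not isolated) | Cc1c(OCC=C)c(F)c([Mg]Cl)c(C(=O)OCc2ccccc2)c1OCC=C | intermediate
14 | chloromagnesium aminoalkoxide, DMF adduct of 13 (not isolated) | Cc1c(OCC=C)c(F)c(C(O[Mg]Cl)N(C)C)c(C(=O)OCc2ccccc2)c1OCC=C | intermediate
15 | benzyl 4,6-bis(allyloxy)-3-fluoro-2-formyl-5-methylbenzoate | Cc1c(OCC=C)c(F)c(C=O)c(C(=O)OCc2ccccc2)c1OCC=C | intermediate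
16 | benzyl 4,6-bis(allyloxy)-2-formyl-3-[3-methoxy-5-methyl-2-(triisopropylsilyloxymethyl)phenoxy]-5-methylbenzoate | COc1cc(C)cc(Oc2c(OCC=C)c(C)c(OCC=C)c(C(=O)OCc3ccccc3)c2C=O)c1CO[Si](C(C)C)(C(C)C)C(C)C | intermediate
17 | benzyl 2-formyl-4,6-dihydroxy-3-[3-methoxy-5-methyl-2-(triisopropylsilyloxymethyl)phenoxy]-5-methylbenzoate | COc1cc(C)cc(Oc2c(O)c(C)c(O)c(C(=O)OCc3ccccc3)c2C=O)c1CO[Si](C(C)C)(C(C)C)C(C)C | intermediate
18 | benzyl 2-formyl-4,6-dihydroxy-3-[2-iodo-5-methoxy-3-methyl-6-(triisopropylsilyloxymethyl)phenoxy]-5-methylbenzoate | COc1cc(C)c(I)c(Oc2c(O)c(C)c(O)c(C(=O)OCc3ccccc3)c2C=O)c1CO[Si](C(C)C)(C(C)C)C(C)C | intermediate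
19 | depsidone formyl benzyl ester: ring C closed; ring A with OMe, Me and CH2OSi(i-Pr)3; ring B with Me, free OH, CO2Bn and CHO | COc1cc(C)c2c(c1CO[Si](C(C)C)(C(C)C)C(C)C)Oc1c(c(C)c(O)c(C(=O)OCc3ccccc3)c1C=O)OC2=O | intermediate
20 | the 2-formylbenzoic acid from 19, benzyl ester cleaved (not isolated) | COc1cc(C)c2c(c1CO[Si](C(C)C)(C(C)C)C(C)C)Oc1c(c(C)c(O)c(C(=O)O)c1C=O)OC2=O | intermediate
21 | racemic lactol: ring D closed as 3-hydroxyphthalide, silyl ether retained | COc1cc(C)c2c(c1CO[Si](C(C)C)(C(C)C)C(C)C)Oc1c(c(C)c(O)c3c1C(O)OC3=O)OC2=O | intermediate
22 | (R)-lactol isobutyrate (acylal), silyl ether retained | COc1cc(C)c2c(c1CO[Si](C(C)C)(C(C)C)C(C)C)Oc1c(c(C)c(O)c3c1[C@H](OC(=O)C(C)C)OC3=O)OC2=O | intermediate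
23 | (R)-lactol isobutyrate with free hydroxymethyl group | COc1cc(C)c2c(c1CO)Oc1c(c(C)c(O)c3c1[C@H](OC(=O)C(C)C)OC3=O)OC2=O | intermediate
24 | CNP0367167.1, (R)-lactol | COc1cc(C)c2c(c1CO)Oc1c(c(C)c(O)c3c1[C@H](O)OC3=O)OC2=O | target

**Step count and risks**

Total step count: 16. Longest linear sequence: 12 steps (steps 1–4 then 9–16; the ring B branch, steps 5–8 then 9–16, is equally long).

Steps most likely to fail:

1. Step 9 (SNAr). Fluoride displacement may be too slow at a fluoroarene that is flanked on both sides and carries two alkoxy donors, so that desilylation by liberated fluoride or addition to the aldehyde takes over. The fallback sets out from 10 and comes back at 16. NBS in MeCN should brominate the same ring position to give benzyl 5-bromo-2,4-dihydroxy-3-methylbenzoate F1. Allyl bromide and K2CO3 then give benzyl 2,4-bis(allyloxy)-5-bromo-3-methylbenzoate F2. TMPMgCl·LiCl metalates between bromine and the ester to the arylmagnesium chloride F3, DMF converts it into the magnesium aminoalkoxide F4, and acidic work-up releases benzyl 4,6-bis(allyloxy)-3-bromo-2-formyl-5-methylbenzoate F5. An Ullmann ether coupling of F5 with phenol 8 (CuI, picolinic acid, K3PO4, DMSO, 90 °C), assisted by the ortho formyl group, rejoins the route at 16. This detour also avoids the electrophilic fluorination of step 6, should ipso-fluorination at the methyl-bearing carbon compete there.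

2. Step 11 (iodination). Site selectivity between the two free ring A positions may be poor (attack ortho to methoxy and para to the ether oxygen), or iodination may go twice. The fallback sets out from 8 and comes back at 18. Iodination of the free phenol (I2, NaHCO3, THF–water, 0 °C) is directed to the carbon ortho to the hydroxyl and para to the methoxy group and should give 2-iodo-5-methoxy-3-methyl-6-{[(triisopropylsilyl)oxy]methyl}phenol F6, whose regiochemistry can be secured before the fragments are joined. SNAr of F6 on 15 (K2CO3, DMF, 90 °C) then gives the iodinated bis(allyl) diaryl ether F7. Deallylation with Pd(PPh3)4 and N-methylaniline at room temperature, where ionisation of the allyl ethers is faster than oxidative addition into the hindered iodide, rejoins the route at 18.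

3. Step 12 (carbonylative lactonisation). Closure of the aroyl palladium to a seven-membered, tetra-ortho-substituted lactone may be slower than intermolecular ester formation, capture by traces of water or hydrodeiodination. The fallback sets out from 18 and comes back at 19. Hydroxycarbonylation (Pd(OAc)2, Xantphos, CO, water, Et3N, dioxane, 80 °C) deliberately intercepts the aroyl palladium with water to give the diaryl ether benzoic acid F8. Dehydrative lactonisation of this hydroxy acid with dicyclohexylcarbodiimide in pyridine, the classical closure of depsidones, rejoins the route at 19.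

**Further compounds**

F1 | step 9 | benzyl 5-bromo-2,4-dihydroxy-3-methylbenzoate | Cc1c(O)c(Br)cc(C(=O)OCc2ccccc2)c1O
F2 | step 9 | benzyl 2,4-bis(allyloxy)-5-bromo-3-methylbenzoate | Cc1c(OCC=C)c(Br)cc(C(=O)OCc2ccccc2)c1OCC=C
F3 | step 9 | arylmagnesium chloride from F2, magnesium between bromine and ester | Cc1c(OCC=C)c(Br)c([Mg]Cl)c(C(=O)OCc2ccccc2)c1OCC=C
F4 | step 9 | chloromagnesium aminoalkoxide, DMF adduct of F3 | Cc1c(OCC=C)c(Br)c(C(O[Mg]Cl)N(C)C)c(C(=O)OCc2ccccc2)c1OCC=C
F5 | step 9 | benzyl 4,6-bis(allyloxy)-3-bromo-2-formyl-5-methylbenzoate | Cc1c(OCC=C)c(Br)c(C=O)c(C(=O)OCc2ccccc2)c1OCC=C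
F6 | step 11 | 2-iodo-5-methoxy-3-methyl-6-{[(triisopropylsilyl)oxy]methyl}phenol | COc1cc(C)c(I)c(O)c1CO[Si](C(C)C)(C(C)C)C(C)C
F7 | step 11 | benzyl 4,6-bis(allyloxy)-2-formyl-3-[2-iodo-5-methoxy-3-methyl-6-(triisopropylsilyloxymethyl)phenoxy]-5-methylbenzoate | COc1cc(C)c(I)c(Oc2c(OCC=C)c(C)c(OCC=C)c(C(=O)OCc3ccccc3)c2C=O)c1CO[Si](C(C)C)(C(C)C)C(C)C
F8 | step 12 | 2-[5-(benzyloxycarbonyl)-6-formyl-2,4-dihydroxy-3-methylphenoxy]-4-methoxy-6-methyl-3-{[(triisopropylsilyl)oxy]methyl}benzoic acid | COc1cc(C)c(C(=O)O)c(Oc2c(O)c(C)c(O)c(C(=O)OCc3ccccc3)c2C=O)c1CO[Si](C(C)C)(C(C)C)C(C)C
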